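**Retrosynthetic overview**

1. 21 ⇒ 16 + 19: the C8–C9 bond of the (7E,9E)-diene in the side chain is made last by hydrozirconation and palladium coupling; the methyl ester comes from the primary alcohol of 14.
2. 14 ⇒ 12 + H2O2 (step 8): the only ring of the target, the 1,2-dioxolane O1–O2–C3–C4–C5, is built by stitching H2O2 between C3 (oxetane carbon, inversion) and C5 (alkene carbon); the ring is closed by the O1–C5 bond.
3. Enabling feature: C5 is a quaternary carbon that carries a methyl group and sits 1,3 to the peroxy carbon C3 across the C4 methylene. C5–CH3 with C5–O1 is therefore the Markovnikov retron of a C5=CH2 alkene, and C3 with its oxygen and two-carbon arm is the retron of a 2,2-disubstituted oxetane.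
4. 12 ⇒ (E)-allylic alcohol 8 (Sharpless epoxide, then oxetane) ⇒ 3-chloro-2-(chloromethyl)prop-1-ene 2 as a four-carbon linchpin (two copper-catalysed couplings, carboalumination, acetylide).
5. Ring order: oxirane (step 5, opened in step 6) → oxetane (step 7, opened in step 8) → 1,2-dioxolane (step 8); the first two are temporary.

Key step: step 8

Remark (assumption): the sense of induction of the chiral acid at C5 in step 8 cannot be predicted from its known alkenol cyclisations; the antipode (from (R)- or (S)-BINOL) that delivers the (5S) centre is the one meant.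

**Step 1**
Reactants: 1 1-bromo-5-chloropentane; 2 3-chloro-2-(chloromethyl)prop-1-ene
Product: 4 8-chloro-2-(chloromethyl)oct-1-ene, via (5-chloropentyl)magnesium bromide 3 (not isolated)
Conditions: Mg, THF; then 2 (3 equiv), Li2CuCl4 (cat.), THF, −20 °C → rt
Reagents that add atoms: none
Why: Kochi-type copper-catalysed Grignard/allylic chloride coupling; SN2 and SN2' attack on the symmetric dichloride give the same product, excess 2 should suppress double alkylation, and the primary alkyl chloride should stay inert.

**Step 2**
Reactants: 4 8-chloro-2-(chloromethyl)oct-1-ene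
Product: 5 10-chloro-4-methylidenedec-1-yne
Conditions: HC≡CMgBr (excess), CuCl (cat.), THF, 50 °C
Reagents that add atoms: ethynylmagnesium bromide, C#C[Mg]Br
Why: Copper-catalysed allylic substitution by the alkynyl Grignard reagent should give the skipped 1,4-enyne (SN2 and SN2' again converge), the allylic chloride reacting far faster than the primary one.

**Step 3**
Reactants: 5 10-chloro-4-methylidenedec-1-yne
Product: 7 (2E)-11-chloro-3-methyl-5-methylideneundec-2-en-1-ol, via (E)-alkenyl(dimethyl)alane 6 (not isolated)
Conditions: Me3Al, Cp2ZrCl2 (cat.), CH2Cl2, 0 °C → rt; then (CH2O)n, THF, 0 °C → rt; aq HCl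
Reagents that add atoms: trimethylaluminium, C[Al](C)C; paraformaldehyde (reacts as formaldehyde), C=O
Why: Negishi zirconium-catalysed methylalumination adds Me and Al syn across the terminal alkyne with Al at the terminus, and hydroxymethylation of the alane with retention fixes the (E)-trisubstituted alkene; the 1,1-disubstituted alkene and the alkyl chloride should not react.

**Step 4**
Reactants: 7 (2E)-11-chloro-3-methyl-5-methylideneundec-2-en-1-ol
Product: 8 (2E)-3-methyl-5-methylidenetridec-2-en-12-yn-1-ol
Conditions: LiC≡CH·H2NCH2CH2NH2 (3 equiv), DMSO, rt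
Reagents that add atoms: lithium acetylide–ethylenediamine complex, [Li+].[C-]#C.NCCN
Why: SN2 displacement of the primary chloride by acetylide in DMSO installs the terminal alkyne after the carboalumination (so only one alkyne was present there); the allylic alcohol is carried as its alkoxide and the base is too weak to move the skipped diene.

**Step 5**
Reactants: 8 (2E)-3-methyl-5-methylidenetridec-2-en-12-yn-1-ol
Product: 9 [(2S,3S)-3-methyl-3-(2-methylidenedec-9-yn-1-yl)oxiran-2-yl]methanol
Conditions: Ti(Oi-Pr)4 (10 mol%), L-(+)-diethyl tartrate (12 mol%), t-BuOOH, 4 Å MS, CH2Cl2, −20 °C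
Reagents that add atoms: tert-butyl hydroperoxide, CC(C)(C)OO
Why: Sharpless asymmetric epoxidation; hydroxyl-directed, reagent-controlled oxygen delivery with the L-(+)-tartrate to the (E)-allylic alcohol should give the (2S,3S)-epoxide, setting the tertiary C–O centre that becomes C3, while the undirected alkene and alkyne stay untouched.

**Step 6**
Reactants: 9 [(2S,3S)-3-methyl-3-(2-methylidenedec-9-yn-1-yl)oxiran-2-yl]methanol
Product: 10 (3S)-3-methyl-5-methylidenetridec-12-yne-1,3-diol
Conditions: NaAlH2(OCH2CH2OCH3)2, THF, 0 °C → rt
Reagents that add atoms: none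
Why: Hydroxyl-directed intramolecular hydride delivery from the alkoxyaluminate opens the 2,3-epoxy alcohol at C2 and should give the 1,3-diol; the tertiary C–O bond is not broken, so its configuration is retained.

**Step 7**
Reactants: 10 (3S)-3-methyl-5-methylidenetridec-12-yne-1,3-diol
Product: 12 (2S)-2-methyl-2-(2-methylidenedec-9-yn-1-yl)oxetane, via primary monotosylate 11 (not isolated)
Conditions: TsCl, Et3N, DMAP (cat.), CH2Cl2, 0 °C; then KOt-Bu, THF, 0 °C → rt
Reagents that add atoms: none
Why: Selective sulfonylation of the primary hydroxyl followed by 4-exo-tet Williamson closure by the tertiary alkoxide; the tertiary C–O bond persists, so the centre stays (S).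

**Step 8**
Reactants: 12 (2S)-2-methyl-2-(2-methylidenedec-9-yn-1-yl)oxetane
Product: 14 2-[(3S,5S)-3,5-dimethyl-5-(oct-7-yn-1-yl)-1,2-dioxolan-3-yl]ethan-1-ol, via (3R)-hydroperoxy alcohol 13 (not isolated)
Conditions: anhydrous H2O2 in Et2O (1.3 equiv), chiral IDPi Brønsted acid (imidodiphosphorimidate with N-SO2CF3 groups on a 3,3'-diaryl-BINOL backbone, 5 mol%), CH2Cl2, −40 → 0 °C; then cyclohexane, 35 °C
Reagents that add atoms: hydrogen peroxide, OO
Why: Proposed new method: the strong, confined chiral acid first activates the oxetane oxygen (by far the most basic site), so that H2O2 attacks the tertiary carbon from the back in a loose SN2 event and gives hydroperoxy alcohol 13 with inversion; on warming, the same acid transfers its proton to the terminal CH2 of the 1,1-disubstituted alkene while the distal peroxy oxygen bonds to the developing tertiary cation in a concerted, asynchronous Markovnikov addition, which makes the O1–C5 bond, closes the ring and turns =CH2 into the C5 methyl. The closest known reactions are the Me3SiOSO2CF3-catalysed perhydrolysis of 2,2-disubstituted oxetanes to 3-hydroperoxy alkanols with inversion and the IDPi-catalysed asymmetric intramolecular hydroalkoxylation of unactivated 1,1-disubstituted alkenols to 2,2-disubstituted tetrahydrofurans; capture of an alkene by a hydroperoxide under a chiral acid is the untested element. The single ring, the 1,2-dioxolane, closes in the 5-exo-trig mode at C5. C3 is controlled by the substrate (stereospecific inversion of the Sharpless-derived centre) and C5 by the catalyst, whose pocket must tell the methyl-forming CH2 face from the n-alkyl face; the acyclic, 1,3-remote C3 should exert little opposing bias. The step needs oxetane opening before alkene protonation (secured by basicity and ring strain), attack of H2O2 at the tertiary and not the primary oxetane carbon (cation-stabilising substitution), capture at C5 by the peroxy oxygen and not the hydroxyl (five- against seven-membered ring), and an inert alkyne (much harder to protonate than the alkene).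

**Step 9**
Reactants: 14 2-[(3S,5S)-3,5-dimethyl-5-(oct-7-yn-1-yl)-1,2-dioxolan-3-yl]ethan-1-ol
Product: 15 2-[(3R,5S)-3,5-dimethyl-5-(oct-7-yn-1-yl)-1,2-dioxolan-3-yl]acetic acid
Conditions: TEMPO (0.2 equiv), PhI(OAc)2 (2.2 equiv), MeCN/H2O 1:1, rt
Reagents that add atoms: water, O
Why: Oxoammonium (TEMPO/PhI(OAc)2) oxidation of the primary alcohol through the aldehyde hydrate to the acid; the tetra-alkyl peroxide and the alkyne are not oxidisable under these conditions and no stereocentre is touched (the C3 descriptor changes only through CIP ranking).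

**Step 10**
Reactants: 15 2-[(3R,5S)-3,5-dimethyl-5-(oct-7-yn-1-yl)-1,2-dioxolan-3-yl]acetic acid
Product: 16 methyl 2-[(3R,5S)-3,5-dimethyl-5-(oct-7-yn-1-yl)-1,2-dioxolan-3-yl]acetate
Conditions: Me3SiCHN2 (hexanes), MeOH/toluene 1:3, 0 °C → rt
Reagents that add atoms: (trimethylsilyl)diazomethane, C[Si](C)(C)C=[N+]=[N-]
Why: Diazoalkane esterification under neutral conditions, which avoids base-induced retro-oxa-Michael opening of the β-peroxy ester.

**Step 11**
Reactants: 17 (3Z)-hex-3-en-1-ol
Product: 18 (3Z)-hex-3-enal
Conditions: Dess–Martin periodinane, NaHCO3, CH2Cl2, 0 °C → rt; used crude at once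
Reagents that add atoms: none
Why: Dess–Martin oxidation under buffered, non-basic conditions should give the β,γ-unsaturated aldehyde without migration of the Z-alkene into conjugation.

**Step 12**
Reactants: 18 (3Z)-hex-3-enal
Product: 19 (1E,4Z)-1-iodohepta-1,4-diene
Conditions: CrCl2 (6 equiv), CHI3 (2 equiv), THF/1,4-dioxane, 0 °C → rt
Reagents that add atoms: iodoform, IC(I)I
Why: Takai olefination through a geminal dichromium species should give the (E)-iodoalkene under non-basic conditions that leave the skipped (Z)-alkene in place.

**Step 13**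
Reactants: 16 methyl 2-[(3R,5S)-3,5-dimethyl-5-(oct-7-yn-1-yl)-1,2-dioxolan-3-yl]acetate; 19 (1E,4Z)-1-iodohepta-1,4-diene
Product: 21 methyl 2-[(3R,5S)-3,5-dimethyl-5-[(7E,9E,12Z)-pentadeca-7,9,12-trien-1-yl]-1,2-dioxolan-3-yl]acetate (target), via (E)-alkenylzirconocene chloride 20 (not isolated)
Conditions: Cp2Zr(H)Cl (1.2 equiv), THF, rt, 20 min; then 19, Pd(PPh3)4 (5 mol%), THF, rt
Reagents that add atoms: none
Why: syn-Hydrozirconation of the terminal alkyne gives the (E)-alkenylzirconocene, and Negishi-type palladium-catalysed alkenyl–alkenyl coupling with retention at both partners should give the (7E,9E)-diene with the (12Z)-alkene carried in; the hindered tetra-alkyl peroxide and the ester are expected to outlast the brief exposure to the hydride.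

**Compound list**

1 | 1-bromo-5-chloropentane | ClCCCCCBr | starting material
2 | 3-chloro-2-(chloromethyl)prop-1-ene | ClCC(=C)CCl | starting material
3 | (5-chloropentyl)magnesium bromide | ClCCCCC[Mg]Br | intermediate
4 | 8-chloro-2-(chloromethyl)oct-1-ene | ClCC(=C)CCCCCCCl | intermediate
5 | 10-chloro-4-methylidenedec-1-yne | C#CCC(=C)CCCCCCCl | intermediate
6 | [(1E)-10-chloro-2-methyl-4-methylidenedec-1-en-1-yl]dimethylalumane | C[Al](C)/C=C(\C)CC(=C)CCCCCCCl | intermediate
7 | (2E)-11-chloro-3-methyl-5-methylideneundec-2-en-1-ol | OC/C=C(\C)CC(=C)CCCCCCCl | intermediate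
8 | (2E)-3-methyl-5-methylidenetridec-2-en-12-yn-1-ol | OC/C=C(\C)CC(=C)CCCCCCC#C | intermediate
9 | [(2S,3S)-3-methyl-3-(2-methylidenedec-9-yn-1-yl)oxiran-2-yl]methanol | C#CCCCCCCC(=C)C[C@]1(C)O[C@H]1CO | intermediate
10 | (3S)-3-methyl-5-methylidenetridec-12-yne-1,3-diol | C#CCCCCCCC(=C)C[C@@](O)(C)CCO | intermediate
11 | (3S)-3-hydroxy-3-methyl-5-methylidenetridec-12-yn-1-yl 4-methylbenzenesulfonate | C#CCCCCCCC(=C)C[C@@](O)(C)CCOS(=O)(=O)c1ccc(C)cc1 | intermediate
12 | (2S)-2-methyl-2-(2-methylidenedec-9-yn-1-yl)oxetane | C#CCCCCCCC(=C)C[C@@]1(C)CCO1 | intermediate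
13 | (3R)-3-hydroperoxy-3-methyl-5-methylidenetridec-12-yn-1-ol | C#CCCCCCCC(=C)C[C@](C)(CCO)OO | intermediate
14 | 2-[(3S,5S)-3,5-dimethyl-5-(oct-7-yn-1-yl)-1,2-dioxolan-3-yl]ethan-1-ol (C3 reads S only because the CIP ranking changes on ring closure) | C#CCCCCCC[C@@]1(C)C[C@](C)(CCO)OO1 | intermediate
15 | 2-[(3R,5S)-3,5-dimethyl-5-(oct-7-yn-1-yl)-1,2-dioxolan-3-yl]acetic acid | C#CCCCCCC[C@@]1(C)C[C@](C)(CC(=O)O)OO1 | intermediate
16 | methyl 2-[(3R,5S)-3,5-dimethyl-5-(oct-7-yn-1-yl)-1,2-dioxolan-3-yl]acetate | C#CCCCCCC[C@@]1(C)C[C@](C)(CC(=O)OC)OO1 | intermediate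
17 | (3Z)-hex-3-en-1-ol | CC/C=C\CCO | starting material
18 | (3Z)-hex-3-enal | CC/C=C\CC=O | intermediate
19 | (1E,4Z)-1-iodohepta-1,4-diene | CC/C=C\C/C=C/I | intermediate
20 | chlorobis(cyclopentadienyl)[(1E)-8-[(3S,5R)-5-(2-methoxy-2-oxoethyl)-3,5-dimethyl-1,2-dioxolan-3-yl]oct-1-en-1-yl]zirconium | Cl[Zr](C1C=CC=C1)(C1C=CC=C1)/C=C/CCCCCC[C@@]1(C)C[C@](C)(CC(=O)OC)OO1 | intermediate
21 | methyl 2-[(3R,5S)-3,5-dimethyl-5-[(7E,9E,12Z)-pentadeca-7,9,12-trien-1-yl]-1,2-dioxolan-3-yl]acetate | CC/C=C\C/C=C/C=C/CCCCCC[C@@]1(C)C[C@](C)(CC(=O)OC)OO1 | target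

Total step count: 13. Longest linear sequence: 11 (steps 1–10 and 13); steps 11–12 make the side-chain iodide. No protecting groups are used.

**Steps most likely to fail**

Step 8 (Proposed new method). Three things may go wrong:
- The oxetane may ionise to a free tertiary cation, with loss of stereochemical fidelity at C3.
- The catalyst may discriminate poorly between the two faces at C5, or the ring closure may be sluggish.
- Intermolecular addition of H2O2 to the alkene, or acid-induced heterolysis of the tertiary hydroperoxide, may then take over.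

The fallback uses known reaction types only and sets out from oxetane 12. Perhydrolysis with anhydrous ethereal H2O2 and catalytic Me3SiOSO2CF3 at −78 → 0 °C should give (3R)-3-hydroperoxy-3-methyl-5-methylidenetridec-12-yn-1-ol 13, now isolated. N-Iodosuccinimide in CH2Cl2 at 0 °C then closes the same O1–C5 bond by 5-exo iodoperoxidation to 2-[(3S,5S)-5-(iodomethyl)-3-methyl-5-(oct-7-yn-1-yl)-1,2-dioxolan-3-yl]ethan-1-ol F1. F1 is separated from its C5 epimer by chromatography; the two are diastereomers because C3 is already fixed. Reduction of the C–I bond with Bu3SnH (about 1.1 equiv, concentrated solution, AIBN) should then give the C5 methyl; iodine abstraction is much faster than stannyl addition to the alkyne, and the high hydride concentration limits β-scission of the peroxide. The fallback comes back to the route at 14. Catalyst control at C5 is traded for a separation.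

Step 13. Hydride transfer from zirconium to the O–O bond or the ester may compete with hydrozirconation, and a slow coupling would prolong contact of the peroxide with zerovalent palladium and phosphine. The fallback sets out from 16. Hydroboration with pinacolborane, catalysed by dicyclohexylborane (5 mol%, neat, rt) and free of metal hydride, should give the isolable methyl 2-[(3R,5S)-3,5-dimethyl-5-[(7E)-8-(4,4,5,5-tetramethyl-1,3,2-dioxaborolan-2-yl)oct-7-en-1-yl]-1,2-dioxolan-3-yl]acetate F2. Suzuki–Miyaura coupling of F2 with 19 (Pd(PPh3)4, aqueous K3PO4, THF, rt) then comes back to the route at 21.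

Step 12. The chromium-mediated olefination may give incomplete E-selectivity, and the stereoisomeric iodide would pass its geometry on to the triene. The fallback sets out from 18. One-carbon homologation with lithiated Me3SiCHN2 (Colvin rearrangement, THF, −78 → 0 °C) should give (4Z)-hept-4-en-1-yne F3. syn-Hydrozirconation with Cp2Zr(H)Cl gives chlorobis(cyclopentadienyl)[(1E,4Z)-hepta-1,4-dien-1-yl]zirconium F4 (not isolated), and iodinolysis with I2 proceeds with retention. The fallback comes back to the route at 19, with the E-geometry fixed by the syn addition instead of by reagent selectivity.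

**Further compounds**

F1 | step 8 | 2-[(3S,5S)-5-(iodomethyl)-3-methyl-5-(oct-7-yn-1-yl)-1,2-dioxolan-3-yl]ethan-1-ol | C#CCCCCCC[C@@]1(CI)C[C@](C)(CCO)OO1
F2 | step 13 | methyl 2-[(3R,5S)-3,5-dimethyl-5-[(7E)-8-(4,4,5,5-tetramethyl-1,3,2-dioxaborolan-2-yl)oct-7-en-1-yl]-1,2-dioxolan-3-yl]acetate | CC1(C)OB(/C=C/CCCCCC[C@@]2(C)C[C@](C)(CC(=O)OC)OO2)OC1(C)C
F3 | step 12 | (4Z)-hept-4-en-1-yne | CC/C=C\CC#C
F4 | step 12 | chlorobis(cyclopentadienyl)[(1E,4Z)-hepta-1,4-dien-1-yl]zirconium | Cl[Zr](C1C=CC=C1)(C1C=CC=C1)/C=C/C/C=C\CC
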